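## Structural features

The target is a germacranolide: a ten-membered carbocycle (C1–C10) with two trisubstituted Z alkenes, C1=C10 (methyl C14) and C4=C5 (methyl C15), fused across C6–C7 to an α-methylene-γ-butyrolactone (O on C6; C11, C12, C13 on C7). The ring fusion is cis (H6 and H7 on the same face), and C6, C7, C8 and C9 form one unbroken row of four stereocentres (6S,7R,8S,9S) in which the C8 hydroxyl and the C9 acyloxy group are syn. C9 is esterified by (2R,3S)-2,3-dimethyloxirane-2-carboxylic acid, whose two methyl groups are cis; this is the epoxide of the E (tiglate) series and adds two adjacent stereocentres outside the ring. The fifth ring stereocentre, the C3 acetate carbinol (3S), stands alone between the C2 methylene and the sp2 carbon C4. Fragile points are the methylene lactone (a Michael acceptor for thiols, amines and phosphines), the epoxy ester and acetate (acyl shift to a free O8, translactonisation from O6 to O8 under base), the allylic C–O bonds at C3, C6 and C9, and the skipped C1=C10 alkene, which can move into conjugation once C3 is a carbonyl. The real difficulty is to close a ten-membered ring holding two cis alkenes and a cis-fused lactone without loss of alkene geometry, late enough that four contiguous stereocentres and a base-sensitive ester set are already in place. The key step uses the isolated position of C3: bonded to the alkene carbon C4 and to no stereocentre, it can be a ketone during ring closure, so the ring is closed at C3–C4 by acylating C4 as an alkenyl metal.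

## Logic of the disconnections

46 ⇒ 45 ⇒ 44 ⇒ 43. The O8–Si bond, the acetyl C–O bond and the C3–H bond are cut in turn. These are the only operations left after ring closure, and C3 is the one stereocentre that a ketone-forming closure cannot carry. The demands are a 1,2- and face-selective reduction on a flexible ring, an acetylation that meets only one free hydroxyl (hence O8 stays silylated), and a non-basic final desilylation.

43 ⇒ 42. The C3–C4 bond is cut. The ring opens to a chain in which every stereocentre, the lactone and the epoxy ester are already present, and the bond joins two sp2 carbons without creating a stereocentre. The forward step must be neutral, must keep the C4=C5 geometry and must run at high dilution.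

42 ⇒ 40 ⇒ 39 ⇒ 38 ⇒ 37. The C3–S bond, the C3 oxidation level and the O–PMB bond are cut. The thioester is too reactive to carry and is made last. C3 is oxidised only after O9 is acylated, because a free O9 hydroxyl would close a six-membered lactone onto an activated C3 across the Z alkene. The oxidations must tolerate the alkenyltin bond, and the thioester must be made without free thiolate because of the methylene lactone.

37 ⇒ 35 + 13, 35 ⇒ 34. The ester C–O bond at O9 and the O9–Si bond are cut. The side chain is attached convergently as a finished enantiopure acid. The demands are a hindered esterification and the removal of a triethylsilyl ether beside a tert-butyldimethylsilyl ether.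

34 ⇒ 31 + 10. The C6–C7 bond and the lactone O6–C12 bond are cut. This is the most simplifying cut: two fragments of similar size, two stereocentres and the lactone from one Barbier reaction. The forward step must give the 6,7-syn adduct (cis-lactone) and the correct face of C7 relative to C8, and the alkenyltin must survive.

31 ⇒ 30 ⇒ 28 + 29. The C13–Br bond (with allylic transposition) and the C7–C11 bond are cut. The whole C11–C13 unit comes from one acrylate. The aldehyde must be stable at C8 during the addition.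

28 ⇒ 27 ⇒ 26 ⇒ 25 ⇒ 17 + 23. After oxidation-level changes at C7 and removal of the O9 silyl group, the C8–C9 bond is cut. An auxiliary-controlled glycolate aldol sets both centres and delivers O8 protected and O9 free, so the two oxygens are differentiated from the start. The demand is 1,2-addition to a Z enal without isomerisation.

23 ⇒ 22 ⇒ 21 ⇒ 19 + 20, 19 ⇒ 18. The C1=C10 bond is cut. A Z-selective phosphonate olefination fixes C2 cis to C9. C3 is carried as a protected alcohol, because a C3 carbonyl at this stage would be a 1,3-dicarbonyl partner.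

10 ⇒ 9 ⇒ 8 ⇒ 6 ⇒ 1 + 2. The C4–Sn bond and the C4=C5 bond are cut. The iodo-ylide olefination fixes the halogen, and later tin, cis to C6. Tin is introduced by lithium exchange on this small fragment, where no lactone or ester is present.

13 ⇒ 12 ⇒ 11. The carboxyl oxidation level and the two epoxide C–O bonds are cut. Reagent-controlled epoxidation of the E allylic alcohol sets both side-chain centres.

17 ⇒ 14 + 15. The N-acyl bond is cut; both pieces are commercial.

## Other disconnections considered

Alternative 1: The cut runs through C5–C6 and the lactone C12–O6 bond. CrCl2 with catalytic NiCl2 would convert the C5 (Z)-alkenyl iodide of the open-chain aldehyde ester A2 into an alkenylchromium species and add it to the C6 aldehyde, closing the ten-membered ring. The C6 chromium alkoxide would then close onto the C12 ester to give A1.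
- In favour: ring, C6 stereocentre and lactone arise in one operation, and no tin or thioester is needed. The C3 acetate is set beforehand on an open chain, where reagent control is more dependable than on a folded macrocycle; on that point the alternative is better than the chosen plan.
- Against: C6 is created during ring closure and must come out cis to the C7 substituent with only the ring conformation to steer it. The C6 aldehyde of A2 sits on C7, which is α to the aldehyde and allylic to the acrylate, so epimerisation or migration of the C11=C13 bond is a standing risk. A1 still needs PMB removal, acylation of the hindered ring hydroxyl at C9 and desilylation.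
- Comparison: both plans need three steps after ring closure, so they are equal in that count. The chosen plan fixes C6 and C7 before cyclisation in an acyclic Barbier reaction, and its ring closure forms no stereocentre, whereas the chromium addition forms one under substrate control.

Alternative 2: The cut is the C1=C10 double bond, traced back to the eleven-membered cyclic sulfone A4 with sulfur between C1 and C10. In situ α-halogenation (CBr2F2, KOH on Al2O3), 1,3-elimination to the episulfone and loss of SO2 would contract the ring to the ten-membered Z,Z-diene A3.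
- In favour: the ring is first closed at the eleven-membered sulfide stage by S-alkylation, which is easier than a direct ten-ring closure. In a ring of this size the extrusion should deliver the ring-cis alkene, so on ring-closure risk and on C1=C10 geometry the alternative is the equal of, or better than, the chosen plan. No palladium or tin is involved.
- Against: the conditions are strongly basic, so A4 cannot carry the lactone, the acetate or the epoxy ester. Its free C9 hydroxyl β to the sulfone invites retro-aldol cleavage or elimination. A3 still needs acylation at C9, removal of three silyl ethers, oxidation of C12 and lactonisation onto O6, acetylation of O3 and PMB removal.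
- Comparison: the chosen plan needs three steps after ring closure against at least six here, and its neutral coupling tolerates the full ester set. Alternative 2 postpones every oxidation-level and acylation problem to the end.

Alternative 3: The cut is C8–C9. SmI2 would reduce the two aldehydes of the lactone dialdehyde A6 (C8 on C7, C9 on C10) to ketyls and couple them, closing the ten-membered ring and creating both carbinols of the diol A5.
- In favour: ring, C8–C9 bond and two stereocentres in one step, and A5 is one acylation away from the target. If the selectivities held, this would be the shortest route, and so better than the chosen plan in step economy.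
- Against: SmI2 is also a reductant for the methylene lactone (conjugate reduction, ketyl–alkene coupling onto C13), the allylic acetate and the allylic lactone C–O bond. The C9 aldehyde is a Z enal whose ketyl is an allyl radical (coupling at C1, loss of geometry). One of four diol diastereomers would be needed, chosen only by the samarium-bridged ring conformation, and C7 next to the C8 aldehyde is epimerisable. The last step would be a regioselective acylation of O9 beside O8 in a syn-diol.
- Comparison: the chosen plan makes C8 and C9 by an auxiliary-controlled aldol that delivers the two oxygens already differentiated, and closes the ring by a step that is blind to stereochemistry. Alternative 3 concentrates ring strain, two stereocentres and chemoselectivity in one reductive step.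

Key step: step 25

Remarks on the chemistry (assumptions, one line each):
- Locants C1–C15 are the germacrane locants (C6 lactone carbinol, C7 bearing C11/C12/C13, C8 hydroxyl, C9 ester, C10 with C14, C4 with C15) and are kept for the 3,4-seco intermediates.
- The oxirane ester is (2R,3S) with carboxyl trans to the C3' methyl, so it is made from (E)-2-methylbut-2-en-1-ol; epoxidation of angelic acid would give the other diastereomer.
- L-(+)-diethyl tartrate is taken to give the (2S,3S)-epoxy alcohol 12 from this E allylic alcohol, as with other E-disubstituted allylic alcohols; if the sense were opposite, the D-tartrate would be used.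
- O8 is carried as a tert-butyldimethylsilyl ether because a more labile triethylsilyl ether is needed on O9 up to the fragment union.

## Route

Step 1
Reactants: 1 ethyltriphenylphosphonium bromide; 2 (tert-butyldimethylsilyloxy)acetaldehyde
Product: 6 (Z)-tert-butyl[(3-iodobut-2-en-1-yl)oxy]dimethylsilane, via ethylidenetriphenylphosphorane 3 (not isolated), via (1-iodoethyl)triphenylphosphonium iodide 4 (not isolated), via (1-iodoethylidene)triphenylphosphorane 5 (not isolated)
Conditions: n-BuLi, THF, 0 °C; I2, −78 °C; NaN(SiMe3)2, −78 → −20 °C; then 2, −78 °C → rt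
Reagents that add atoms: iodine, II
Why: Stork–Zhao olefination: the iodinated non-stabilised ylide 5 adds to the aldehyde under kinetic control and should give the 2-iodoalkene with iodine cis to the CH2O carbon (Z), which fixes the later C4=C5 geometry.

Step 2
Reactants: 6 (Z)-tert-butyl[(3-iodobut-2-en-1-yl)oxy]dimethylsilane
Product: 8 (Z)-tert-butyldimethyl{[3-(tributylstannyl)but-2-en-1-yl]oxy}silane, via alkenyllithium 7 (not isolated)
Conditions: t-BuLi (2.1 equiv), Et2O, −78 °C; Bu3SnCl, −78 °C → rt
Reagents that add atoms: tributyltin chloride, CCCC[Sn](Cl)(CCCC)CCCC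
Why: Iodine–lithium exchange and trapping of 7 with Bu3SnCl both proceed with retention at the sp2 carbon; ether and −78 °C keep the cis-disposed silyl group from migrating to carbon.

Step 3
Reactants: 8 (Z)-tert-butyldimethyl{[3-(tributylstannyl)but-2-en-1-yl]oxy}silane
Product: 9 (Z)-3-(tributylstannyl)but-2-en-1-ol
Conditions: Bu4NF, THF, 0 °C
Reagents that add atoms: none
Why: Fluoride cleavage of a primary silyl ether; alkenylstannanes are inert to Bu4NF.

Step 4
Reactants: 9 (Z)-3-(tributylstannyl)but-2-en-1-ol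
Product: 10 (Z)-3-(tributylstannyl)but-2-enal
Conditions: MnO2 (excess), CH2Cl2, rt, dark
Reagents that add atoms: none
Why: Allylic oxidation with MnO2 under neutral conditions should leave the C–Sn bond and the Z geometry untouched; the aldehyde is used at once.

Step 5
Reactants: 11 (E)-2-methylbut-2-en-1-ol
Product: 12 [(2S,3S)-2,3-dimethyloxiran-2-yl]methanol
Conditions: Ti(OiPr)4 (cat.), L-(+)-diethyl tartrate (cat.), t-BuOOH, 4 Å MS, CH2Cl2, −20 °C
Reagents that add atoms: tert-butyl hydroperoxide, CC(C)(C)OO
Why: Sharpless asymmetric epoxidation: syn oxygen transfer to the E alkene keeps the two methyl groups cis, and the tartrate sets both stereocentres.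

Step 6
Reactants: 12 [(2S,3S)-2,3-dimethyloxiran-2-yl]methanol
Product: 13 (2R,3S)-2,3-dimethyloxirane-2-carboxylic acid
Conditions: RuCl3 (cat.), NaIO4, MeCN/EtOAc/H2O, 0 °C → rt
Reagents that add atoms: water, O
Why: RuO4-mediated oxidation of a primary epoxy alcohol to the acid through the aldehyde hydrate; the epoxide is inert, and the C2 descriptor changes only because the carboxyl now outranks C3.

Step 7
Reactants: 14 (R)-4-benzyloxazolidin-2-one; 15 (tert-butyldimethylsilyloxy)acetic acid
Product: 17 (R)-4-benzyl-3-[(tert-butyldimethylsilyloxy)acetyl]oxazolidin-2-one, via mixed pivalic anhydride 16 (not isolated)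
Conditions: 15, t-BuCOCl, Et3N, THF, −20 °C; then LiCl, 14, rt
Reagents that add atoms: none
Why: N-Acylation of the oxazolidinone by a mixed anhydride under LiCl/Et3N activation; attack occurs at the less hindered glycolyl carbonyl.

Step 8
Reactants: 18 3-[(4-methoxybenzyl)oxy]propan-1-ol
Product: 19 3-[(4-methoxybenzyl)oxy]propanal
Conditions: TEMPO (cat.), PhI(OAc)2, CH2Cl2, rt
Reagents that add atoms: none
Why: TEMPO-catalysed oxidation of a primary alcohol stops at the aldehyde in the absence of water.

Step 9
Reactants: 19 3-[(4-methoxybenzyl)oxy]propanal; 20 methyl 2-[bis(2,2,2-trifluoroethoxy)phosphoryl]propanoate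
Product: 21 methyl (Z)-5-[(4-methoxybenzyl)oxy]-2-methylpent-2-enoate
Conditions: 20, KN(SiMe3)2, 18-crown-6, THF, −78 °C; then 19
Reagents that add atoms: none
Why: Still–Gennari olefination: the electron-poor phosphonate eliminates fast from the kinetic adduct and should give the Z-trisubstituted enoate, placing C2 cis to the future C9.

Step 10
Reactants: 21 methyl (Z)-5-[(4-methoxybenzyl)oxy]-2-methylpent-2-enoate
Product: 22 (Z)-5-[(4-methoxybenzyl)oxy]-2-methylpent-2-en-1-ol
Conditions: i-Bu2AlH, CH2Cl2, −78 °C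
Reagents that add atoms: none
Why: 1,2-Reduction of the enoate to the allylic alcohol without change of alkene geometry.

Step 11
Reactants: 22 (Z)-5-[(4-methoxybenzyl)oxy]-2-methylpent-2-en-1-ol
Product: 23 (Z)-5-[(4-methoxybenzyl)oxy]-2-methylpent-2-enal
Conditions: MnO2, CH2Cl2, rt
Reagents that add atoms: none
Why: Neutral allylic oxidation; the Z enal is not stored, to avoid isomerisation to the E isomer.

Step 12
Reactants: 17 (R)-4-benzyl-3-[(tert-butyldimethylsilyloxy)acetyl]oxazolidin-2-one; 23 (Z)-5-[(4-methoxybenzyl)oxy]-2-methylpent-2-enal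
Product: 25 (R)-4-benzyl-3-[(2R,3S,4Z)-2-(tert-butyldimethylsilyloxy)-3-hydroxy-7-(4-methoxybenzyloxy)-4-methylhept-4-enoyl]oxazolidin-2-one, via dibutylboron Z-enolate 24 (not isolated)
Conditions: Bu2BOTf, i-Pr2NEt, CH2Cl2, 0 °C; 23, −78 → 0 °C; H2O2, pH 7 buffer, MeOH, 0 °C
Reagents that add atoms: none
Why: Evans syn-aldol: the Z boron enolate 24 reacts through a closed chair on the face away from the benzyl group, and the R auxiliary should give the 2R,3S adduct, i.e. the C8/C9 syn-diol with O8 silylated and O9 free. 1,2-Addition to the enal is fast at −78 °C.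

Step 13
Reactants: 25 (R)-4-benzyl-3-[(2R,3S,4Z)-2-(tert-butyldimethylsilyloxy)-3-hydroxy-7-(4-methoxybenzyloxy)-4-methylhept-4-enoyl]oxazolidin-2-one
Product: 26 (R)-4-benzyl-3-[(2R,3S,4Z)-2-(tert-butyldimethylsilyloxy)-7-(4-methoxybenzyloxy)-4-methyl-3-(triethylsilyloxy)hept-4-enoyl]oxazolidin-2-one
Conditions: Et3SiOTf, 2,6-lutidine, CH2Cl2, −78 °C
Reagents that add atoms: triethylsilyl triflate, CC[Si](CC)(CC)OS(=O)(=O)C(F)(F)F
Why: Silylation of the secondary allylic alcohol; triethylsilyl is chosen so that it can later be removed beside the tert-butyldimethylsilyl ether on O8.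

Step 14
Reactants: 26 (R)-4-benzyl-3-[(2R,3S,4Z)-2-(tert-butyldimethylsilyloxy)-7-(4-methoxybenzyloxy)-4-methyl-3-(triethylsilyloxy)hept-4-enoyl]oxazolidin-2-one
Product: 27 (2S,3S,4Z)-2-(tert-butyldimethylsilyloxy)-7-(4-methoxybenzyloxy)-4-methyl-3-(triethylsilyloxy)hept-4-en-1-ol
Conditions: LiBH4, MeOH (1 equiv), THF, 0 °C
Reagents that add atoms: none
Why: Reductive removal of the auxiliary: hydride attacks the exocyclic imide carbonyl and releases the primary alcohol and the oxazolidinone.

Step 15
Reactants: 27 (2S,3S,4Z)-2-(tert-butyldimethylsilyloxy)-7-(4-methoxybenzyloxy)-4-methyl-3-(triethylsilyloxy)hept-4-en-1-ol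
Product: 28 (2R,3S,4Z)-2-(tert-butyldimethylsilyloxy)-7-(4-methoxybenzyloxy)-4-methyl-3-(triethylsilyloxy)hept-4-enal
Conditions: DMP, pyridine, CH2Cl2, 0 °C → rt
Reagents that add atoms: none
Why: Dess–Martin oxidation under buffered conditions should give the α-silyloxy aldehyde without epimerisation at C8.

Step 16
Reactants: 28 (2R,3S,4Z)-2-(tert-butyldimethylsilyloxy)-7-(4-methoxybenzyloxy)-4-methyl-3-(triethylsilyloxy)hept-4-enal; 29 methyl acrylate
Product: 30 methyl (4S,5S,6Z)-4-(tert-butyldimethylsilyloxy)-3-hydroxy-9-(4-methoxybenzyloxy)-6-methyl-2-methylidene-5-(triethylsilyloxy)non-6-enoate (both C3 epimers)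
Conditions: 29 (neat, excess), DABCO, MeOH (2 equiv), rt
Reagents that add atoms: none
Why: Morita–Baylis–Hillman reaction: the amine–acrylate zwitterion adds to the activated α-oxygenated aldehyde and the amine is eliminated. The new carbinol is not controlled and need not be, since it becomes sp2 in the next step.

Step 17
Reactants: 30 methyl (4S,5S,6Z)-4-(tert-butyldimethylsilyloxy)-3-hydroxy-9-(4-methoxybenzyloxy)-6-methyl-2-methylidene-5-(triethylsilyloxy)non-6-enoate
Product: 31 methyl (2Z,4S,5S,6Z)-2-(bromomethyl)-4-(tert-butyldimethylsilyloxy)-9-(4-methoxybenzyloxy)-6-methyl-5-(triethylsilyloxy)nona-2,6-dienoate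
Conditions: NBS, Me2S, CH2Cl2, 0 °C → rt
Reagents that add atoms: N-bromosuccinimide, O=C1CCC(=O)N1Br
Why: The Corey–Kim-type sulfonium reagent activates the allylic alcohol and bromide substitutes with allylic transposition (SN2'); the preferred trisubstituted enoate has C8 cis to CH2Br.

Step 18
Reactants: 31 methyl (2Z,4S,5S,6Z)-2-(bromomethyl)-4-(tert-butyldimethylsilyloxy)-9-(4-methoxybenzyloxy)-6-methyl-5-(triethylsilyloxy)nona-2,6-dienoate; 10 (Z)-3-(tributylstannyl)but-2-enal
Product: 34 (6R,7S,8S,9S,1(10)Z,4Z)-8-(tert-butyldimethylsilyloxy)-3-(4-methoxybenzyloxy)-4-(tributylstannyl)-9-(triethylsilyloxy)-3,4-secogermacra-1(10),4,11(13)-trien-12,6-olide, via allylindium dibromide 32 (not isolated), via seco hydroxy ester 33 (not isolated)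
Conditions: In, THF/H2O (3:1), rt; then PPTS (cat.), PhMe, 60 °C
Reagents that add atoms: none
Why: Barbier-type indium allylation (SE2' through C7) then lactonisation: the allylindium with C8 cis to CH2In reacts through a closed chair with the aldehyde substituent equatorial and C8 axial, which should give the 6,7-syn adduct and hence the cis-lactone. The face of C7 is set by C8: its hydrogen eclipses the C7=C11 bond (allylic strain against CH2In), the C9 alkenyl chain stands anti to the incoming aldehyde and the non-chelating silyl ether lies outside, which corresponds to 6R,7S as drawn. Anhydrous PPTS then closes the five-membered lactone and spares the stannane and the silyl ethers.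

Step 19
Reactants: 34 (6R,7S,8S,9S,1(10)Z,4Z)-8-(tert-butyldimethylsilyloxy)-3-(4-methoxybenzyloxy)-4-(tributylstannyl)-9-(triethylsilyloxy)-3,4-secogermacra-1(10),4,11(13)-trien-12,6-olide
Product: 35 (6R,7S,8S,9S,1(10)Z,4Z)-8-(tert-butyldimethylsilyloxy)-9-hydroxy-3-(4-methoxybenzyloxy)-4-(tributylstannyl)-3,4-secogermacra-1(10),4,11(13)-trien-12,6-olide
Conditions: PPTS, MeOH/CH2Cl2, 0 °C
Reagents that add atoms: none
Why: Acid-catalysed methanolysis cleaves the triethylsilyl ether much faster than the secondary tert-butyldimethylsilyl ether; PMB ether, lactone and stannane are stable to PPTS.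

Step 20
Reactants: 35 (6R,7S,8S,9S,1(10)Z,4Z)-8-(tert-butyldimethylsilyloxy)-9-hydroxy-3-(4-methoxybenzyloxy)-4-(tributylstannyl)-3,4-secogermacra-1(10),4,11(13)-trien-12,6-olide; 13 (2R,3S)-2,3-dimethyloxirane-2-carboxylic acid
Product: 37 (6R,7S,8S,9S,1(10)Z,4Z)-8-(tert-butyldimethylsilyloxy)-9-[(2R,3S)-2,3-dimethyloxirane-2-carbonyloxy]-3-(4-methoxybenzyloxy)-4-(tributylstannyl)-3,4-secogermacra-1(10),4,11(13)-trien-12,6-olide, via mixed trichlorobenzoic anhydride 36 (not isolated)
Conditions: 13, 2,4,6-Cl3C6H2COCl, Et3N, PhMe, rt; then 35, DMAP, PhMe, rt → 40 °C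
Reagents that add atoms: none
Why: Yamaguchi esterification: DMAP transfers the epoxy acyl group from the mixed anhydride to the hindered allylic alcohol, and the epoxide stereocentres are not involved. O9 is acylated now because a free O9 hydroxyl would later lactonise onto an activated C3 carbonyl.

Step 21
Reactants: 37 (6R,7S,8S,9S,1(10)Z,4Z)-8-(tert-butyldimethylsilyloxy)-9-[(2R,3S)-2,3-dimethyloxirane-2-carbonyloxy]-3-(4-methoxybenzyloxy)-4-(tributylstannyl)-3,4-secogermacra-1(10),4,11(13)-trien-12,6-olide
Product: 38 (6R,7S,8S,9S,1(10)Z,4Z)-8-(tert-butyldimethylsilyloxy)-9-[(2R,3S)-2,3-dimethyloxirane-2-carbonyloxy]-3-hydroxy-4-(tributylstannyl)-3,4-secogermacra-1(10),4,11(13)-trien-12,6-olide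
Conditions: DDQ, CH2Cl2/pH 7 buffer, 0 °C
Reagents that add atoms: none
Why: Oxidative cleavage of the p-methoxybenzyl ether through the benzylic cation; the buffer keeps the medium neutral so that the alkenyltin bond is not protonated.

Step 22
Reactants: 38 (6R,7S,8S,9S,1(10)Z,4Z)-8-(tert-butyldimethylsilyloxy)-9-[(2R,3S)-2,3-dimethyloxirane-2-carbonyloxy]-3-hydroxy-4-(tributylstannyl)-3,4-secogermacra-1(10),4,11(13)-trien-12,6-olide
Product: 39 (6R,7S,8S,9S,1(10)Z,4Z)-8-(tert-butyldimethylsilyloxy)-9-[(2R,3S)-2,3-dimethyloxirane-2-carbonyloxy]-3-oxo-4-(tributylstannyl)-3,4-secogermacra-1(10),4,11(13)-trien-12,6-olide (C3 aldehyde)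
Conditions: DMP, pyridine, CH2Cl2, 0 °C
Reagents that add atoms: none
Why: Dess–Martin oxidation; buffer and short reaction time should keep the C1=C10 alkene from moving into conjugation with the new aldehyde.

Step 23
Reactants: 39 (6R,7S,8S,9S,1(10)Z,4Z)-8-(tert-butyldimethylsilyloxy)-9-[(2R,3S)-2,3-dimethyloxirane-2-carbonyloxy]-3-oxo-4-(tributylstannyl)-3,4-secogermacra-1(10),4,11(13)-trien-12,6-olide
Product: 40 (6R,7S,8S,9S,1(10)Z,4Z)-8-(tert-butyldimethylsilyloxy)-9-[(2R,3S)-2,3-dimethyloxirane-2-carbonyloxy]-4-(tributylstannyl)-3,4-secogermacra-1(10),4,11(13)-trien-12,6-olid-3-oic acid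
Conditions: NaClO2, NaH2PO4, 2-methylbut-2-ene, t-BuOH/H2O, 0 °C
Reagents that add atoms: sodium chlorite, [Na+].[O-]Cl=O
Why: Pinnick oxidation: chlorous acid adds to the aldehyde and fragments to the acid; excess 2-methylbut-2-ene removes HOCl before it can attack the alkenes or the C–Sn bond.

Step 24
Reactants: 40 (6R,7S,8S,9S,1(10)Z,4Z)-8-(tert-butyldimethylsilyloxy)-9-[(2R,3S)-2,3-dimethyloxirane-2-carbonyloxy]-4-(tributylstannyl)-3,4-secogermacra-1(10),4,11(13)-trien-12,6-olid-3-oic acid
Product: 42 S-phenyl (6R,7S,8S,9S,1(10)Z,4Z)-8-(tert-butyldimethylsilyloxy)-9-[(2R,3S)-2,3-dimethyloxirane-2-carbonyloxy]-4-(tributylstannyl)-3,4-secogermacra-1(10),4,11(13)-trien-12,6-olide-3-thioate, via acid chloride 41 (not isolated)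
Conditions: Me2C=C(Cl)NMe2, CH2Cl2, 0 °C; then CuSPh, THF, 0 °C → rt
Reagents that add atoms: CuSPh (copper benzenethiolate), [Cu]Sc1ccccc1
Why: Neutral conversion into the acid chloride with the α-chloroenamine, then acylation of the copper thiolate, a known thioester synthesis. No free thiolate is present, so the methylene lactone is not attacked, and no base is there to shift the skipped alkene.

Step 25
Reactants: 42 S-phenyl (6R,7S,8S,9S,1(10)Z,4Z)-8-(tert-butyldimethylsilyloxy)-9-[(2R,3S)-2,3-dimethyloxirane-2-carbonyloxy]-4-(tributylstannyl)-3,4-secogermacra-1(10),4,11(13)-trien-12,6-olide-3-thioate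
Product: 43 (6S,7S,8S,9S,1(10)Z,4Z)-8-(tert-butyldimethylsilyloxy)-9-[(2R,3S)-2,3-dimethyloxirane-2-carbonyloxy]-3-oxogermacra-1(10),4,11(13)-trien-12,6-olide
Conditions: Pd2(dba)3 (5 mol %), P(2-furyl)3 (20 mol %), CuOP(O)Ph2 (2 equiv), THF, 2 mM, slow addition of 42, rt → 40 °C
Reagents that add atoms: none
Why: Intramolecular Liebeskind–Srogl ketone synthesis, the thioester counterpart of an acylative Stille macrocyclisation. Zerovalent palladium inserts into the C3–S bond of 42, assisted by the monovalent copper salt CuOP(O)Ph2, which binds sulfur and hands its phosphinate to tin. The alkenyl group then moves from tin to palladium with retention at C4, and reductive elimination from the acyl(alkenyl)palladium species forms C3–C4. The ten-membered ring is closed end to end through an eleven-membered palladacycle; both reacting carbons are sp2, the two Z alkenes and the cis-lactone pre-bend the chain, and high dilution with slow addition suppresses dimerisation. No stereocentre is formed. The step must keep the Z geometry of C4=C5, which the stereoretentive transmetalation secures, and must leave C1=C10 out of conjugation, which the base-free medium secures. Sulfur leaves as insoluble CuSPh, which is not a Michael donor toward the methylene lactone, and tin leaves as its phosphinate. Lactone, epoxy ester and silyl ether are untouched because no nucleophile or base is present.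

Step 26
Reactants: 43 (6S,7S,8S,9S,1(10)Z,4Z)-8-(tert-butyldimethylsilyloxy)-9-[(2R,3S)-2,3-dimethyloxirane-2-carbonyloxy]-3-oxogermacra-1(10),4,11(13)-trien-12,6-olide
Product: 44 (3S,6S,7S,8S,9S,1(10)Z,4Z)-8-(tert-butyldimethylsilyloxy)-9-[(2R,3S)-2,3-dimethyloxirane-2-carbonyloxy]-3-hydroxygermacra-1(10),4,11(13)-trien-12,6-olide
Conditions: (R)-2-methyl-CBS-oxazaborolidine (0.3 equiv), catecholborane, PhMe, −78 °C
Reagents that add atoms: none
Why: Corey–Bakshi–Shibata reduction: the ketone binds to the catalyst boron anti to the larger alkenyl side (C4) and hydride is delivered to the face that should give 3S with the R catalyst. Reduction is 1,2 only, and lactone and esters are inert at −78 °C.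

Step 27
Reactants: 44 (3S,6S,7S,8S,9S,1(10)Z,4Z)-8-(tert-butyldimethylsilyloxy)-9-[(2R,3S)-2,3-dimethyloxirane-2-carbonyloxy]-3-hydroxygermacra-1(10),4,11(13)-trien-12,6-olide
Product: 45 (3S,6S,7S,8S,9S,1(10)Z,4Z)-3-acetoxy-8-(tert-butyldimethylsilyloxy)-9-[(2R,3S)-2,3-dimethyloxirane-2-carbonyloxy]germacra-1(10),4,11(13)-trien-12,6-olide
Conditions: Ac2O, pyridine, DMAP (cat.), CH2Cl2, 0 °C
Reagents that add atoms: acetic anhydride, CC(=O)OC(C)=O
Why: DMAP-catalysed acetylation of the only free hydroxyl group.

Step 28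
Reactants: 45 (3S,6S,7S,8S,9S,1(10)Z,4Z)-3-acetoxy-8-(tert-butyldimethylsilyloxy)-9-[(2R,3S)-2,3-dimethyloxirane-2-carbonyloxy]germacra-1(10),4,11(13)-trien-12,6-olide
Product: 46 (3S,6S,7R,8S,9S,1(10)Z,4Z)-3-acetoxy-8-hydroxy-9-[(2R,3S)-2,3-dimethyloxirane-2-carbonyloxy]germacra-1(10),4,11(13)-trien-12,6-olide (CNP0137407.9)
Conditions: HF·pyridine, pyridine, THF, 0 °C → rt
Reagents that add atoms: none
Why: Fluoride cleavage of the silyl ether under buffered, weakly acidic conditions, which should avoid acyl migration from O9 to O8 and translactonisation to O8.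

## Compound list

1 | ethyltriphenylphosphonium bromide | CC[P+](c1ccccc1)(c1ccccc1)c1ccccc1.[Br-] | starting material
2 | (tert-butyldimethylsilyloxy)acetaldehyde | O=CCO[Si](C)(C)C(C)(C)C | starting material
3 | ethylidenetriphenylphosphorane | CC=P(c1ccccc1)(c1ccccc1)c1ccccc1 | intermediate
4 | (1-iodoethyl)triphenylphosphonium iodide | CC(I)[P+](c1ccccc1)(c1ccccc1)c1ccccc1.[I-] | intermediate
5 | (1-iodoethylidene)triphenylphosphorane | CC(I)=P(c1ccccc1)(c1ccccc1)c1ccccc1 | intermediate
6 | (Z)-tert-butyl[(3-iodobut-2-en-1-yl)oxy]dimethylsilane | C/C(I)=C/CO[Si](C)(C)C(C)(C)C | intermediate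
7 | (E)-[4-(tert-butyldimethylsilyloxy)but-2-en-2-yl]lithium | [Li]/C(C)=C\CO[Si](C)(C)C(C)(C)C | intermediate
8 | (Z)-tert-butyldimethyl{[3-(tributylstannyl)but-2-en-1-yl]oxy}silane | CCCC[Sn](CCCC)(CCCC)/C(C)=C\CO[Si](C)(C)C(C)(C)C | intermediate
9 | (Z)-3-(tributylstannyl)but-2-en-1-ol | CCCC[Sn](CCCC)(CCCC)/C(C)=C\CO | intermediate
10 | (Z)-3-(tributylstannyl)but-2-enal | CCCC[Sn](CCCC)(CCCC)/C(C)=C\C=O | intermediate
11 | (E)-2-methylbut-2-en-1-ol | C/C=C(\C)CO | starting material
12 | [(2S,3S)-2,3-dimethyloxiran-2-yl]methanol | OC[C@]1(C)O[C@H]1C | intermediate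
13 | (2R,3S)-2,3-dimethyloxirane-2-carboxylic acid | OC(=O)[C@]1(C)O[C@H]1C | intermediate
14 | (R)-4-benzyloxazolidin-2-one | O=C1N[C@H](Cc2ccccc2)CO1 | starting material
15 | (tert-butyldimethylsilyloxy)acetic acid | OC(=O)CO[Si](C)(C)C(C)(C)C | starting material
16 | (tert-butyldimethylsilyloxy)acetic pivalic anhydride | CC(C)(C)C(=O)OC(=O)CO[Si](C)(C)C(C)(C)C | intermediate
17 | (R)-4-benzyl-3-[(tert-butyldimethylsilyloxy)acetyl]oxazolidin-2-one | O=C(CO[Si](C)(C)C(C)(C)C)N1[C@H](Cc2ccccc2)COC1=O | intermediate
18 | 3-[(4-methoxybenzyl)oxy]propan-1-ol | COc1ccc(COCCCO)cc1 | starting material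
19 | 3-[(4-methoxybenzyl)oxy]propanal | COc1ccc(COCCC=O)cc1 | intermediate
20 | methyl 2-[bis(2,2,2-trifluoroethoxy)phosphoryl]propanoate | COC(=O)C(C)P(=O)(OCC(F)(F)F)OCC(F)(F)F | starting material
21 | methyl (Z)-5-[(4-methoxybenzyl)oxy]-2-methylpent-2-enoate | COC(=O)/C(C)=C\CCOCc1ccc(OC)cc1 | intermediate
22 | (Z)-5-[(4-methoxybenzyl)oxy]-2-methylpent-2-en-1-ol | OC/C(C)=C\CCOCc1ccc(OC)cc1 | intermediate
23 | (Z)-5-[(4-methoxybenzyl)oxy]-2-methylpent-2-enal | O=C/C(C)=C\CCOCc1ccc(OC)cc1 | intermediate
24 | dibutylboron Z-enolate of 17 | CCCCB(CCCC)O/C(=C\O[Si](C)(C)C(C)(C)C)N1[C@H](Cc2ccccc2)COC1=O | intermediate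
25 | (R)-4-benzyl-3-[(2R,3S,4Z)-2-(tert-butyldimethylsilyloxy)-3-hydroxy-7-(4-methoxybenzyloxy)-4-methylhept-4-enoyl]oxazolidin-2-one | COc1ccc(COCC/C=C(/C)[C@H](O)[C@@H](O[Si](C)(C)C(C)(C)C)C(=O)N2[C@H](Cc3ccccc3)COC2=O)cc1 | intermediate
26 | (R)-4-benzyl-3-[(2R,3S,4Z)-2-(tert-butyldimethylsilyloxy)-7-(4-methoxybenzyloxy)-4-methyl-3-(triethylsilyloxy)hept-4-enoyl]oxazolidin-2-one | COc1ccc(COCC/C=C(/C)[C@H](O[Si](CC)(CC)CC)[C@@H](O[Si](C)(C)C(C)(C)C)C(=O)N2[C@H](Cc3ccccc3)COC2=O)cc1 | intermediate
27 | (2S,3S,4Z)-2-(tert-butyldimethylsilyloxy)-7-(4-methoxybenzyloxy)-4-methyl-3-(triethylsilyloxy)hept-4-en-1-ol | COc1ccc(COCC/C=C(/C)[C@H](O[Si](CC)(CC)CC)[C@@H](O[Si](C)(C)C(C)(C)C)CO)cc1 | intermediate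
28 | (2R,3S,4Z)-2-(tert-butyldimethylsilyloxy)-7-(4-methoxybenzyloxy)-4-methyl-3-(triethylsilyloxy)hept-4-enal | COc1ccc(COCC/C=C(/C)[C@H](O[Si](CC)(CC)CC)[C@@H](O[Si](C)(C)C(C)(C)C)C=O)cc1 | intermediate
29 | methyl acrylate | C=CC(=O)OC | starting material
30 | methyl (4S,5S,6Z)-4-(tert-butyldimethylsilyloxy)-3-hydroxy-9-(4-methoxybenzyloxy)-6-methyl-2-methylidene-5-(triethylsilyloxy)non-6-enoate (C3 epimers) | COc1ccc(COCC/C=C(/C)[C@H](O[Si](CC)(CC)CC)[C@@H](O[Si](C)(C)C(C)(C)C)C(O)C(=C)C(=O)OC)cc1 | intermediate
31 | methyl (2Z,4S,5S,6Z)-2-(bromomethyl)-4-(tert-butyldimethylsilyloxy)-9-(4-methoxybenzyloxy)-6-methyl-5-(triethylsilyloxy)nona-2,6-dienoate | COc1ccc(COCC/C=C(/C)[C@H](O[Si](CC)(CC)CC)[C@@H](O[Si](C)(C)C(C)(C)C)/C=C(\CBr)C(=O)OC)cc1 | intermediate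
32 | allylindium dibromide derived from 31 (InBr2 in place of Br) | COc1ccc(COCC/C=C(/C)[C@H](O[Si](CC)(CC)CC)[C@@H](O[Si](C)(C)C(C)(C)C)/C=C(\C[In](Br)Br)C(=O)OC)cc1 | intermediate
33 | methyl (6R,7S,8S,9S,1(10)Z,4Z)-8-(tert-butyldimethylsilyloxy)-6-hydroxy-3-(4-methoxybenzyloxy)-4-(tributylstannyl)-9-(triethylsilyloxy)-3,4-secogermacra-1(10),4,11(13)-trien-12-oate | COC(=O)C(=C)[C@@H]([C@@H](O)/C=C(/C)[Sn](CCCC)(CCCC)CCCC)[C@H](O[Si](C)(C)C(C)(C)C)[C@@H](O[Si](CC)(CC)CC)/C(C)=C\CCOCc1ccc(OC)cc1 | intermediate
34 | (6R,7S,8S,9S,1(10)Z,4Z)-8-(tert-butyldimethylsilyloxy)-3-(4-methoxybenzyloxy)-4-(tributylstannyl)-9-(triethylsilyloxy)-3,4-secogermacra-1(10),4,11(13)-trien-12,6-olide | C=C1C(=O)O[C@@H](/C=C(/C)[Sn](CCCC)(CCCC)CCCC)[C@H]1[C@H](O[Si](C)(C)C(C)(C)C)[C@@H](O[Si](CC)(CC)CC)/C(C)=C\CCOCc2ccc(OC)cc2 | intermediate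
35 | 9-hydroxy analogue of 34 (O9 free) | C=C1C(=O)O[C@@H](/C=C(/C)[Sn](CCCC)(CCCC)CCCC)[C@H]1[C@H](O[Si](C)(C)C(C)(C)C)[C@@H](O)/C(C)=C\CCOCc2ccc(OC)cc2 | intermediate
36 | (2R,3S)-2,3-dimethyloxirane-2-carboxylic 2,4,6-trichlorobenzoic anhydride | O=C(OC(=O)[C@]1(C)O[C@H]1C)c2c(Cl)cc(Cl)cc2Cl | intermediate
37 | (6R,7S,8S,9S,1(10)Z,4Z)-8-(tert-butyldimethylsilyloxy)-9-[(2R,3S)-2,3-dimethyloxirane-2-carbonyloxy]-3-(4-methoxybenzyloxy)-4-(tributylstannyl)-3,4-secogermacra-1(10),4,11(13)-trien-12,6-olide | C=C1C(=O)O[C@@H](/C=C(/C)[Sn](CCCC)(CCCC)CCCC)[C@H]1[C@H](O[Si](C)(C)C(C)(C)C)[C@@H](OC(=O)[C@]2(C)O[C@H]2C)/C(C)=C\CCOCc3ccc(OC)cc3 | intermediate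
38 | 3-hydroxy analogue of 37 (C3 primary alcohol) | C=C1C(=O)O[C@@H](/C=C(/C)[Sn](CCCC)(CCCC)CCCC)[C@H]1[C@H](O[Si](C)(C)C(C)(C)C)[C@@H](OC(=O)[C@]2(C)O[C@H]2C)/C(C)=C\CCO | intermediate
39 | C3 aldehyde corresponding to 38 | C=C1C(=O)O[C@@H](/C=C(/C)[Sn](CCCC)(CCCC)CCCC)[C@H]1[C@H](O[Si](C)(C)C(C)(C)C)[C@@H](OC(=O)[C@]2(C)O[C@H]2C)/C(C)=C\CC=O | intermediate
40 | C3 carboxylic acid corresponding to 38 | C=C1C(=O)O[C@@H](/C=C(/C)[Sn](CCCC)(CCCC)CCCC)[C@H]1[C@H](O[Si](C)(C)C(C)(C)C)[C@@H](OC(=O)[C@]2(C)O[C@H]2C)/C(C)=C\CC(=O)O | intermediate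
41 | C3 acid chloride corresponding to 40 | C=C1C(=O)O[C@@H](/C=C(/C)[Sn](CCCC)(CCCC)CCCC)[C@H]1[C@H](O[Si](C)(C)C(C)(C)C)[C@@H](OC(=O)[C@]2(C)O[C@H]2C)/C(C)=C\CC(=O)Cl | intermediate
42 | S-phenyl C3 thioester of 40: lactone-bearing C4 alkenylstannane, key-step precursor (6R,7S,8S,9S) | C=C1C(=O)O[C@@H](/C=C(/C)[Sn](CCCC)(CCCC)CCCC)[C@H]1[C@H](O[Si](C)(C)C(C)(C)C)[C@@H](OC(=O)[C@]2(C)O[C@H]2C)/C(C)=C\CC(=O)Sc3ccccc3 | intermediate
43 | (6S,7S,8S,9S,1(10)Z,4Z)-8-(tert-butyldimethylsilyloxy)-9-[(2R,3S)-2,3-dimethyloxirane-2-carbonyloxy]-3-oxogermacra-1(10),4,11(13)-trien-12,6-olide | C=C1C(=O)O[C@H]2/C=C(/C)C(=O)C/C=C(/C)[C@H](OC(=O)[C@]3(C)O[C@H]3C)[C@@H](O[Si](C)(C)C(C)(C)C)[C@@H]12 | intermediate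
44 | (3S,6S,7S,8S,9S)-3-hydroxy analogue of 43 | C=C1C(=O)O[C@H]2/C=C(/C)[C@@H](O)C/C=C(/C)[C@H](OC(=O)[C@]3(C)O[C@H]3C)[C@@H](O[Si](C)(C)C(C)(C)C)[C@@H]12 | intermediate
45 | (3S,6S,7S,8S,9S)-3-acetoxy analogue of 43 | C=C1C(=O)O[C@H]2/C=C(/C)[C@@H](OC(C)=O)C/C=C(/C)[C@H](OC(=O)[C@]3(C)O[C@H]3C)[C@@H](O[Si](C)(C)C(C)(C)C)[C@@H]12 | intermediate
46 | (3S,6S,7R,8S,9S,1(10)Z,4Z)-3-acetoxy-8-hydroxy-9-[(2R,3S)-2,3-dimethyloxirane-2-carbonyloxy]germacra-1(10),4,11(13)-trien-12,6-olide | C=C1C(=O)O[C@H]2/C=C(/C)[C@@H](OC(C)=O)C/C=C(/C)[C@H](OC(=O)[C@]3(C)O[C@H]3C)[C@@H](O)[C@@H]12 | target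

## Step count and least certain steps

Total: 28 steps. Longest linear sequence: 21 steps (18 → 46, steps 8–28).

Step 25 (key step). The fully substituted, hindered alkenyltin may transmetalate too slowly, so that protodestannylation and intermolecular acylation compete; zerovalent palladium may also ionise the allylic C9 ester or the C6 lactone C–O bond, and strain may slow reductive elimination. Fallback, from 39 back to 43: iododestannylation of 39 with I2 gives the alkenyl iodide aldehyde F1. CrCl2 with catalytic NiCl2 (DMSO/THF, high dilution) adds C4 to the C3 aldehyde and closes the ring to the macrocyclic allylic alcohol F2 (mixture at C3). Oxidation of F2 with DMP gives 43. The same C3–C4 bond is made, but by carbonyl addition instead of cross-coupling.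

Step 18. Facial selectivity at C7 may be poor (approach syn to the C9 chain) and the syn preference may erode if the allylindium equilibrates, which would give C6/C7 diastereomers. Fallback, from 30 back to 33: acetylation (Ac2O, DMAP) gives the acetate F3. SN2' borylation (B2pin2, CuCl, LiCl, KOAc, DMF) gives the allylboronate F4 with C8 cis to CH2B. Allylboration of 10 in toluene goes through a tighter boron chair and, if needed, a chiral BINOL-derived phosphoric acid imposes the facial sense from the reagent side. The borate ester F5 is hydrolysed to 33 and lactonised as in step 18.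

Step 26. The folded ten-membered enone may impose its own facial bias against the catalyst, and the uncatalysed background reduction would then lower selectivity. Fallback, from 43 back to 45: Luche reduction (NaBH4, CeCl3·7H2O, MeOH, −78 °C) reduces from the exposed face. If this gives the 3R alcohol F6, a Mitsunobu reaction with acetic acid (PPh3, DIAD, PhMe, 0 °C) installs the acetate with inversion and gives 45 directly.

Step 16. Addition to the hindered α,β-dioxygenated aldehyde may be slow, and prolonged amine exposure may cause epimerisation at C8 or β-elimination of the C9 silyloxy group. Fallback, from 28 back to 30: hydroalumination of methyl propiolate with i-Bu2AlH and N-methylmorpholine N-oxide (THF, 0 °C) gives the α-aluminoacrylate F7, which adds to 28 at 0 °C without amine base.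

Step 21. The tin may be lost by oxidation or by protonation from the acidic hydroquinone. Fallback, from 37 back to 38: I2 converts 37 into the alkenyl iodide F8, DDQ then cleaves the PMB ether to the alcohol F9, and PdCl2(PPh3)2 with Bu3SnSnBu3 (THF, 60 °C) reinstalls tin to give 38.

## Further compounds

F1 | step 25 | alkenyl iodide aldehyde (39 with I in place of SnBu3) | C=C1C(=O)O[C@@H](/C=C(/C)I)[C@H]1[C@H](O[Si](C)(C)C(C)(C)C)[C@@H](OC(=O)[C@]2(C)O[C@H]2C)/C(C)=C\CC=O
F2 | step 25 | macrocyclic allylic alcohol, C3 epimers (43 with CHOH at C3) | C=C1C(=O)O[C@H]2/C=C(/C)C(O)C/C=C(/C)[C@H](OC(=O)[C@]3(C)O[C@H]3C)[C@@H](O[Si](C)(C)C(C)(C)C)[C@@H]12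
F3 | step 18 | acetate of 30 | COc1ccc(COCC/C=C(/C)[C@H](O[Si](CC)(CC)CC)[C@@H](O[Si](C)(C)C(C)(C)C)C(OC(C)=O)C(=C)C(=O)OC)cc1
F4 | step 18 | pinacol allylboronate (31 with Bpin in place of Br) | COc1ccc(COCC/C=C(/C)[C@H](O[Si](CC)(CC)CC)[C@@H](O[Si](C)(C)C(C)(C)C)/C=C(\CB2OC(C)(C)C(C)(C)O2)C(=O)OC)cc1
F5 | step 18 | pinacol borate ester of 33 (O6–Bpin) | COC(=O)C(=C)[C@@H]([C@@H](OB1OC(C)(C)C(C)(C)O1)/C=C(/C)[Sn](CCCC)(CCCC)CCCC)[C@H](O[Si](C)(C)C(C)(C)C)[C@@H](O[Si](CC)(CC)CC)/C(C)=C\CCOCc2ccc(OC)cc2
F6 | step 26 | 3R alcohol (C3 epimer of 44) | C=C1C(=O)O[C@H]2/C=C(/C)[C@H](O)C/C=C(/C)[C@H](OC(=O)[C@]3(C)O[C@H]3C)[C@@H](O[Si](C)(C)C(C)(C)C)[C@@H]12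
F7 | step 16 | [1-(methoxycarbonyl)ethenyl]diisobutylaluminium | COC(=O)C(=C)[Al](CC(C)C)CC(C)C
F8 | step 21 | alkenyl iodide PMB ether (37 with I in place of SnBu3) | C=C1C(=O)O[C@@H](/C=C(/C)I)[C@H]1[C@H](O[Si](C)(C)C(C)(C)C)[C@@H](OC(=O)[C@]2(C)O[C@H]2C)/C(C)=C\CCOCc3ccc(OC)cc3
F9 | step 21 | alkenyl iodide alcohol (38 with I in place of SnBu3) | C=C1C(=O)O[C@@H](/C=C(/C)I)[C@H]1[C@H](O[Si](C)(C)C(C)(C)C)[C@@H](OC(=O)[C@]2(C)O[C@H]2C)/C(C)=C\CCO
A1 | alternative 1 | germacranolide with C8 silyl ether and C9 PMB ether | C=C1C(=O)O[C@H]2/C=C(/C)[C@@H](OC(C)=O)C/C=C(/C)[C@H](OCc3ccc(OC)cc3)[C@@H](O[Si](C)(C)C(C)(C)C)[C@@H]12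
A2 | alternative 1 | open-chain methyl ester with C5 (Z)-alkenyl iodide and C6 aldehyde | COC(=O)C(=C)[C@@H](C=O)[C@H](O[Si](C)(C)C(C)(C)C)[C@@H](OCc1ccc(OC)cc1)/C(C)=C\C[C@H](OC(C)=O)/C(C)=C\I
A3 | alternative 2 | ten-membered Z,Z-diene C9 carbinol | C=C(CO[Si](C)(C)C(C)(C)C)[C@@H]1[C@H](OCc2ccc(OC)cc2)[C@@H](O)/C(C)=C\C[C@H](O[Si](C)(C)C(C)(C)C)/C(C)=C\[C@@H]1O[Si](C)(C)C(C)(C)C
A4 | alternative 2 | eleven-membered cyclic sulfone with sulfur between C1 and C10 | C=C(CO[Si](C)(C)C(C)(C)C)[C@@H]1[C@H](OCc2ccc(OC)cc2)[C@@H](O)C(C)S(=O)(=O)CC[C@H](O[Si](C)(C)C(C)(C)C)/C(C)=C\[C@@H]1O[Si](C)(C)C(C)(C)C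
A5 | alternative 3 | germacranolide C8,C9-diol | C=C1C(=O)O[C@H]2/C=C(/C)[C@@H](OC(C)=O)C/C=C(/C)[C@H](O)[C@@H](O)[C@@H]12
A6 | alternative 3 | lactone dialdehyde with C8 and C9 aldehydes | C=C1C(=O)O[C@@H](/C=C(/C)[C@@H](OC(C)=O)C/C=C(/C)C=O)[C@H]1C=O
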